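The earlier runs and the new flask were generated by integration from invented constants, and the scatter is random.

The rate constants are not at hand, so this reckoning counts turnovers, in fractions of the charge.

| flask | free monomer | protic impurity | initiator | remark | time |
|---|---|---|---|---|---|
| alder | 0.42 M | 0.093 M | 0.1 mol% | run made earlier |  |
| birch | 0.42 M | 0.14 M | 0.1 mol% | run made earlier |  |
| spring | 0.42 M | 0.0840 M | 0.1 mol% |  | 20 min |
| noon | 0.42 M | 0.250 M | 0.1 mol% |  | 20 min |

| run | time / min | monomer in chains / % |
|---|---|---|
| alder | 4.00 | 69.3 |
| alder | 8.00 | 71.3 |
| alder | 12.0 | 71.5 |
| alder | 15.0 | 71.3 |
| alder | 20.0 | 71.4 |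
| birch | 4.00 | 59.4 |
| birch | 8.00 | 61.3 |
| birch | 12.0 | 61.6 |
| birch | 15.0 | 62.0 |
| birch | 20.0 | 61.8 |

(standard deviation of a reading: 0.3 percentage points)

* which of the two ends with the longer chains by the average number of monomer units in a chain (living and dead chains, two that joined counted as one) ("neither" if they lie within 10%) (spring / noon / neither)
* average number of monomer units in a chain (living and dead chains, two that joined counted as one) at the end, spring
* average number of monomer units in a chain (living and dead chains, two that joined counted as one) at the end, noon

- the average divides the monomer in chains by the number of chains, living and dead together; two radicals that join make one chain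
- the earlier runs do not show the number of chains; that part of a forecast is a guess

1. For spring and noon the ration is 1000: the monomer charged per initiator charged. It equals the degree of polymerisation if every monomer enters a chain and each initiator leaves one chain.
2. Each initiator that breaks up gives two initiating radicals. If their chains all join in pairs, one chain stands per initiator; if none join, two stand. The length therefore lies between the fraction in chains times the ration, divided by two, and that product undivided. The earlier runs do not show the number of chains, so this step is assumed.
3. Suppose each protic impurity takes one free monomer, leaving a room of one minus their ratio. In the alder run, the room of 77.9% holds 71.4%, a filling of 0.917. In the birch run, the room of 66.7% holds 61.8%, a filling of 0.927.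
4. Spring has a room of 80.0%, and noon 40.5%. With the mean filling 0.922, the spring bracket runs from 369 to 800, and the noon bracket from 187 to 405.
5. This reckoning commits to one chain per initiator: 738 for spring and 373 for noon.
6. The forecast gives 960 for spring and 530 for noon, with spring longer, and warns: “The chain count is an assumption, so the ranges are wide.” Both values stand above these tops.

The flask gives 735 for spring and 386 for noon, so spring ends longer, and both lie inside the brackets.

    2 growing radical → dead chain (k = 1.70 × 10⁶ L mol⁻¹ s⁻¹)
    protic impurity + free monomer → quenched substrate (k = 0.487 L mol⁻¹ s⁻¹)
    free monomer + growing radical → monomer in chains + growing radical, rate k3*[growing radical]*[free monomer] (k = 10200 L mol⁻¹ s⁻¹)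
    free monomer + initiating radical → growing radical + monomer in chains (k = 4.56 × 10⁵ L mol⁻¹ s⁻¹)
    initiator → 2 initiating radical (k = 0.0170 s⁻¹)

In spring at 20.0 min, dead chain stands at 4.20 × 10⁻⁴ M, equal to the initiator charged, 4.20 × 10⁻⁴ M, so the ration times the 73.5% in chains gives 735. A neighbouring flask is like noon but with 0.4 mol% of initiator, which cuts the ration to 250. Its 45.2% in chains then reckons to 113 units per chain, and the flask gives 114.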